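The route rests on closing the dihydrofuran ring at O1–C7a by intramolecular nucleophilic aromatic substitution. It exploits that C7a of the benzofuran benzene ring stands para to C5, the carbon bound to C2 of the chromenone: a nitrile on C5 (its carbon later becomes chromenone C2) activates C7a, and a nitro group on C7a, which earlier directs the vicarious nucleophilic substitution that builds the C3a side chain, leaves as nitrite. The precursor is an open-chain (1R,2S)-1,2-diaryl-propane-1,3-diol from an Evans syn-aldol, its primary hydroxyl capped as trityl ether; the C1 alkoxide attacks ipso in one operation. A one-pot Claisen–Schmidt/Algar–Flynn–Oyamada sequence and hydrogenolysis finish the synthesis.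

Key step: step 8

Remark: the locants O1, C2, C3, C3a, C4 to C7 and C7a refer to the dihydrobenzofuran of the target; four benzyl ethers and one trityl ether are the only protecting groups.

Step 1
Reactants: 1 3-hydroxy-4-nitrobenzonitrile
Product: 2 3-(benzyloxy)-4-nitrobenzonitrile
Conditions: BnBr, K2CO3, DMF, 60 °C
Reagents that add atoms: benzyl bromide, BrCc1ccccc1
Why: Williamson etherification of an acidic nitrophenol gives a benzyl ether that should survive base, acid and hydride and fall in the final hydrogenolysis.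

Step 2
Reactants: 2 3-(benzyloxy)-4-nitrobenzonitrile
Product: 4 tert-butyl 2-[3-(benzyloxy)-5-cyano-2-nitrophenyl]acetate, via σH adduct 3 (not isolated)
Conditions: ClCH2CO2t-Bu, potassium tert-butoxide (2.5 equiv), DMF, −40 → −20 °C; then aq. NH4Cl
Reagents that add atoms: tert-butyl chloroacetate, ClCC(=O)OC(C)(C)C
Why: Vicarious nucleophilic substitution of hydrogen: the chloro ester carbanion adds at the only CH position ortho to the nitro group (the para position carries the nitrile), and base-induced loss of HCl from adduct 3 restores the arene.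

Step 3
Reactants: 4 tert-butyl 2-[3-(benzyloxy)-5-cyano-2-nitrophenyl]acetate
Product: 5 2-[3-(benzyloxy)-5-cyano-2-nitrophenyl]acetic acid
Conditions: CF3CO2H/CH2Cl2 (1:4), rt
Reagents that add atoms: none
Why: Acidolysis of the tert-butyl ester should leave the benzyl aryl ether, the nitrile and the nitro group untouched.

Step 4
Reactants: 5 2-[3-(benzyloxy)-5-cyano-2-nitrophenyl]acetic acid, 6 (R)-4-benzyl-1,3-oxazolidin-2-one
Product: 8 (4R)-4-benzyl-3-{[3-(benzyloxy)-5-cyano-2-nitrophenyl]acetyl}-1,3-oxazolidin-2-one, via mixed pivalic anhydride 7 (not isolated)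
Conditions: t-BuCOCl, Et3N, THF, −20 °C; then 6, LiCl, rt
Reagents that add atoms: none
Why: N-acylation of the oxazolidinone through the mixed anhydride under LiCl activation gives the imide for the Evans aldol without strong base next to the acidic nitroarylacetyl CH2.

Step 5
Reactants: 8 (4R)-4-benzyl-3-{[3-(benzyloxy)-5-cyano-2-nitrophenyl]acetyl}-1,3-oxazolidin-2-one, 9 4-(benzyloxy)-3-methoxybenzaldehyde
Product: 11 (4R)-4-benzyl-3-{(2R,3R)-3-[4-(benzyloxy)-3-methoxyphenyl]-2-[3-(benzyloxy)-5-cyano-2-nitrophenyl]-3-hydroxypropanoyl}-1,3-oxazolidin-2-one, via boron enolate 10 (not isolated)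
Conditions: n-Bu2BOTf, i-Pr2NEt, CH2Cl2, −78 → 0 °C; 9, −78 → 0 °C; then pH 7 buffer, MeOH, 30% H2O2, 0 °C
Reagents that add atoms: none
Why: Evans syn-aldol: the Z boron enolate 10 reacts through a closed chair transition state in which the (R)-benzyl group of the auxiliary shields one enolate face, which should set both new centres (2R,3R), the syn relationship and absolute sense that lead to the (2R,3S) trans-dihydrobenzofuran.

Step 6
Reactants: 11 the aldol adduct
Product: 12 3-(benzyloxy)-5-{(1R,2S)-1-[4-(benzyloxy)-3-methoxyphenyl]-1,3-dihydroxypropan-2-yl}-4-nitrobenzonitrile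
Conditions: LiBH4, MeOH (1.5 equiv), THF, 0 °C
Reagents that add atoms: none
Why: Reductive cleavage of the imide by lithium borohydride should release the primary alcohol and the auxiliary without touching the nitrile or nitro group and without epimerising either stereocentre.

Step 7
Reactants: 12 the (1R,2S)-diol
Product: 13 3-(benzyloxy)-5-{(1R,2S)-1-[4-(benzyloxy)-3-methoxyphenyl]-1-hydroxy-3-(trityloxy)propan-2-yl}-4-nitrobenzonitrile
Conditions: Ph3CCl, Et3N, DMAP (cat.), CH2Cl2, rt
Reagents that add atoms: trityl chloride, ClC(c1ccccc1)(c1ccccc1)c1ccccc1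
Why: Tritylation is selective for the primary hydroxyl on steric grounds and gives a base-stable ether that cannot migrate to the secondary oxygen, so that only the benzylic alkoxide is available for ring closure.

Step 8
Reactants: 13 the trityl ether
Product: 16 (2R,3S)-7-(benzyloxy)-2-[4-(benzyloxy)-3-methoxyphenyl]-3-[(trityloxy)methyl]-2,3-dihydro-1-benzofuran-5-carbonitrile, via sodium alkoxide 14 (not isolated), via anionic σ-adduct 15 (not isolated)
Conditions: NaH (1.2 equiv), THF/DMF (4:1), 0 °C → rt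
Reagents that add atoms: none
Why: Deprotonation gives the secondary benzylic alkoxide 14, which adds to the nitro-bearing arene carbon to give the cyclohexadienyl anion 15, stabilised by the para nitrile, and loss of nitrite rearomatises the ring. The closest known reaction type is the intramolecular nucleophilic aromatic substitution of an activated nitro group by an alkoxide (denitrative etherification). The dihydrofuran ring closes in the 5-exo-trig mode at the arene carbon, forming the O1–C7a bond. No new stereocentre is created: C2 keeps its configuration because its C–O bond is never broken, C3 was set in the aldol step, and any base-induced epimerisation at the nitrobenzylic C3 before closure should drain through the less strained transition state to the same trans product. The step needs attack by the secondary and not the primary oxygen, which the trityl ether secures, and attack at the nitro-bearing carbon, which is secured by the para nitrile, by the twist of the nitro group out of the ring plane between its two ortho substituents and by the five-membered transition state.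

Step 9
Reactants: 16 the dihydrobenzofuran-5-carbonitrile
Product: 18 (2R,3S)-7-(benzyloxy)-2-[4-(benzyloxy)-3-methoxyphenyl]-3-[(trityloxy)methyl]-2,3-dihydro-1-benzofuran-5-carbaldehyde, via N-aluminio aldimine 17 (not isolated)
Conditions: i-Bu2AlH (1.5 equiv), toluene, −78 °C; then aq. potassium sodium tartrate, rt
Reagents that add atoms: water, O
Why: Addition of one hydride from diisobutylaluminium hydride to the nitrile stops at the aluminated aldimine 17, which hydrolyses on work-up to the aldehyde, while the ethers and the dihydrobenzofuran are inert.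

Step 10
Reactants: 19 1-(2,4,6-trihydroxyphenyl)ethanone
Product: 20 1-[2,4-bis(benzyloxy)-6-hydroxyphenyl]ethanone
Conditions: BnBr (2.1 equiv), K2CO3, acetone, reflux
Reagents that add atoms: benzyl bromide, BrCc1ccccc1
Why: Williamson etherification in which one ortho hydroxyl stays free because its hydrogen bond to the ketone lowers its nucleophilicity, leaving the phenol needed for the pyranone ring.

Step 11
Reactants: 18 the dihydrobenzofuran-5-carbaldehyde, 20 1-[2,4-bis(benzyloxy)-6-hydroxyphenyl]ethanone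
Product: 23 5,7-bis(benzyloxy)-2-{(2R,3S)-7-(benzyloxy)-2-[4-(benzyloxy)-3-methoxyphenyl]-3-[(trityloxy)methyl]-2,3-dihydro-1-benzofuran-5-yl}-3-hydroxy-4H-chromen-4-one, via chalcone 21 (not isolated), via dihydroflavonol 22 (not isolated)
Conditions: KOH, EtOH/THF, rt; then 30% H2O2, 0 °C → rt
Reagents that add atoms: hydrogen peroxide, OO
Why: Claisen–Schmidt condensation to the 2'-hydroxychalcone 21, followed in the same flask by the Algar–Flynn–Oyamada reaction (alkaline peroxide oxidation, ring closure by the phenoxide and dehydrogenation of dihydroflavonol 22), should give the 3-hydroxyflavone, and the two dihydrobenzofuran stereocentres carry no acidic hydrogen under these conditions.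

Step 12
Reactants: 23 the protected flavonol
Product: 24 2,3-dehydrosilychristin
Conditions: H2 (1 atm), 10% Pd/C, THF/MeOH, rt
Reagents that add atoms: none
Why: Hydrogenolysis should cleave the four benzyl ethers and the trityl ether in one operation, while the flavonol enone and the benzylic C2–O1 bond of the dihydrobenzofuran are expected to react more slowly under these mild conditions.

Compound list

1 | 3-hydroxy-4-nitrobenzonitrile | N#Cc1ccc([N+](=O)[O-])c(O)c1 | starting material
2 | 3-(benzyloxy)-4-nitrobenzonitrile | N#Cc1ccc([N+](=O)[O-])c(OCc2ccccc2)c1 | intermediate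
3 | potassium σH adduct of the chloro ester carbanion at C5 of 2 (not isolated) | CC(C)(C)OC(=O)C(Cl)C1C=C(C#N)C=C(OCc2ccccc2)C1=[N+]([O-])[O-].[K+] | intermediate
4 | tert-butyl 2-[3-(benzyloxy)-5-cyano-2-nitrophenyl]acetate | CC(C)(C)OC(=O)Cc1cc(C#N)cc(OCc2ccccc2)c1[N+](=O)[O-] | intermediate
5 | 2-[3-(benzyloxy)-5-cyano-2-nitrophenyl]acetic acid | OC(=O)Cc1cc(C#N)cc(OCc2ccccc2)c1[N+](=O)[O-] | intermediate
6 | (R)-4-benzyl-1,3-oxazolidin-2-one | O=C1N[C@H](Cc2ccccc2)CO1 | starting material
7 | mixed anhydride of 5 and pivalic acid (not isolated) | CC(C)(C)C(=O)OC(=O)Cc1cc(C#N)cc(OCc2ccccc2)c1[N+](=O)[O-] | intermediate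
8 | (4R)-4-benzyl-3-{[3-(benzyloxy)-5-cyano-2-nitrophenyl]acetyl}-1,3-oxazolidin-2-one | O=C(Cc1cc(C#N)cc(OCc2ccccc2)c1[N+](=O)[O-])N1[C@H](Cc2ccccc2)COC1=O | intermediate
9 | 4-(benzyloxy)-3-methoxybenzaldehyde | COc1cc(C=O)ccc1OCc1ccccc1 | starting material
10 | Z dibutylboron enolate of 8 (not isolated) | CCCCB(CCCC)O/C(=C\c1cc(C#N)cc(OCc2ccccc2)c1[N+](=O)[O-])N1[C@H](Cc2ccccc2)COC1=O | intermediate
11 | (4R)-4-benzyl-3-{(2R,3R)-3-[4-(benzyloxy)-3-methoxyphenyl]-2-[3-(benzyloxy)-5-cyano-2-nitrophenyl]-3-hydroxypropanoyl}-1,3-oxazolidin-2-one | COc1cc([C@H](O)[C@@H](c2cc(C#N)cc(OCc3ccccc3)c2[N+](=O)[O-])C(=O)N2[C@H](Cc3ccccc3)COC2=O)ccc1OCc1ccccc1 | intermediate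
12 | 3-(benzyloxy)-5-{(1R,2S)-1-[4-(benzyloxy)-3-methoxyphenyl]-1,3-dihydroxypropan-2-yl}-4-nitrobenzonitrile | COc1cc([C@H](O)[C@@H](c2cc(C#N)cc(OCc3ccccc3)c2[N+](=O)[O-])CO)ccc1OCc1ccccc1 | intermediate
13 | 3-(benzyloxy)-5-{(1R,2S)-1-[4-(benzyloxy)-3-methoxyphenyl]-1-hydroxy-3-(trityloxy)propan-2-yl}-4-nitrobenzonitrile | COc1cc([C@H](O)[C@@H](c2cc(C#N)cc(OCc3ccccc3)c2[N+](=O)[O-])COC(c2ccccc2)(c2ccccc2)c2ccccc2)ccc1OCc1ccccc1 | intermediate
14 | sodium alkoxide of 13 (not isolated) | COc1cc([C@H]([O-])[C@@H](c2cc(C#N)cc(OCc3ccccc3)c2[N+](=O)[O-])COC(c2ccccc2)(c2ccccc2)c2ccccc2)ccc1OCc1ccccc1.[Na+] | intermediate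
15 | sodium salt of the anionic σ-adduct formed by attack of the alkoxide oxygen on the nitro-bearing carbon (not isolated) | COc1cc([C@@H]2OC3([N+](=O)[O-])C(OCc4ccccc4)=C[C-](C#N)C=C3[C@H]2COC(c2ccccc2)(c2ccccc2)c2ccccc2)ccc1OCc1ccccc1.[Na+] | intermediate
16 | (2R,3S)-7-(benzyloxy)-2-[4-(benzyloxy)-3-methoxyphenyl]-3-[(trityloxy)methyl]-2,3-dihydro-1-benzofuran-5-carbonitrile | COc1cc([C@@H]2Oc3c(OCc4ccccc4)cc(C#N)cc3[C@H]2COC(c2ccccc2)(c2ccccc2)c2ccccc2)ccc1OCc1ccccc1 | intermediate
17 | N-(diisobutylaluminio) aldimine of 18 (not isolated) | COc1cc([C@@H]2Oc3c(OCc4ccccc4)cc(C=N[Al](CC(C)C)CC(C)C)cc3[C@H]2COC(c2ccccc2)(c2ccccc2)c2ccccc2)ccc1OCc1ccccc1 | intermediate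
18 | (2R,3S)-7-(benzyloxy)-2-[4-(benzyloxy)-3-methoxyphenyl]-3-[(trityloxy)methyl]-2,3-dihydro-1-benzofuran-5-carbaldehyde | COc1cc([C@@H]2Oc3c(OCc4ccccc4)cc(C=O)cc3[C@H]2COC(c2ccccc2)(c2ccccc2)c2ccccc2)ccc1OCc1ccccc1 | intermediate
19 | 1-(2,4,6-trihydroxyphenyl)ethanone | CC(=O)c1c(O)cc(O)cc1O | starting material
20 | 1-[2,4-bis(benzyloxy)-6-hydroxyphenyl]ethanone | CC(=O)c1c(O)cc(OCc2ccccc2)cc1OCc1ccccc1 | intermediate
21 | (E)-1-[2,4-bis(benzyloxy)-6-hydroxyphenyl]-3-{(2R,3S)-7-(benzyloxy)-2-[4-(benzyloxy)-3-methoxyphenyl]-3-[(trityloxy)methyl]-2,3-dihydro-1-benzofuran-5-yl}prop-2-en-1-one (chalcone, not isolated) | COc1cc([C@@H]2Oc3c(OCc4ccccc4)cc(/C=C/C(=O)c4c(O)cc(OCc5ccccc5)cc4OCc4ccccc4)cc3[C@H]2COC(c2ccccc2)(c2ccccc2)c2ccccc2)ccc1OCc1ccccc1 | intermediate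
22 | 5,7-bis(benzyloxy)-2-{(2R,3S)-7-(benzyloxy)-2-[4-(benzyloxy)-3-methoxyphenyl]-3-[(trityloxy)methyl]-2,3-dihydro-1-benzofuran-5-yl}-3-hydroxy-2,3-dihydro-4H-chromen-4-one (dihydroflavonol, mixture at the two new centres, not isolated) | COc1cc([C@@H]2Oc3c(OCc4ccccc4)cc(C4Oc5cc(OCc6ccccc6)cc(OCc6ccccc6)c5C(=O)C4O)cc3[C@H]2COC(c2ccccc2)(c2ccccc2)c2ccccc2)ccc1OCc1ccccc1 | intermediate
23 | 5,7-bis(benzyloxy)-2-{(2R,3S)-7-(benzyloxy)-2-[4-(benzyloxy)-3-methoxyphenyl]-3-[(trityloxy)methyl]-2,3-dihydro-1-benzofuran-5-yl}-3-hydroxy-4H-chromen-4-one | COc1cc([C@@H]2Oc3c(OCc4ccccc4)cc(-c4oc5cc(OCc6ccccc6)cc(OCc6ccccc6)c5c(=O)c4O)cc3[C@H]2COC(c2ccccc2)(c2ccccc2)c2ccccc2)ccc1OCc1ccccc1 | intermediate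
24 | 2,3-dehydrosilychristin, 3,5,7-trihydroxy-2-[(2R,3S)-7-hydroxy-2-(4-hydroxy-3-methoxyphenyl)-3-(hydroxymethyl)-2,3-dihydro-1-benzofuran-5-yl]-4H-chromen-4-one | COc1cc([C@@H]2Oc3c(O)cc(-c4oc5cc(O)cc(O)c5c(=O)c4O)cc3[C@H]2CO)ccc1O | target

Total step count: 12. Longest linear sequence: 11 steps (steps 1 to 9, 11 and 12; step 10 prepares the acetophenone branch).

Steps most likely to fail

Step 8 (key step). The risk is that deprotonation at the nitrobenzylic C3–H competes with attack by oxygen, which could lead to C–C fragmentation with loss of aldehyde 9, or that displacement of the hindered nitro group is too slow. The fallback sets out from 13 and changes the leaving group and the mechanism. Reduction with Fe powder and NH4Cl in EtOH/H2O at 70 °C should give the aniline F1. Sandmeyer bromination (t-BuONO, CuBr2, MeCN, 0 °C → rt) should then give the aryl bromide F2. An intramolecular Ullmann etherification of the free secondary alcohol (CuI, 3,4,7,8-tetramethyl-1,10-phenanthroline, Cs2CO3, toluene, 110 °C) would close the same O1–C7a bond, and the fallback comes back to the route at 16.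

Step 11. The risk is that the phenoxide opens the chalcone epoxide in the 5-exo sense, favoured by the 6'-benzyloxy group, which leads to aurone formation in place of the flavonol. The fallback sets out from chalcone 21, isolated after the condensation alone (KOH, EtOH/THF, rt). Oxidative cyclisation with catalytic I2 in DMSO at 120 °C should give the 3-unsubstituted flavone F3. Epoxidation of its C2–C3 bond with dimethyldioxirane (acetone/CH2Cl2, 0 °C) would give the 2,3-epoxyflavanone F4, which catalytic TsOH should open to the 3-hydroxyflavone, and the fallback comes back to the route at 23.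

Step 12. The risk is over-reduction, i.e. hydrogenolysis of the doubly benzylic C2–O1 bond once the para phenol is free, or stalling before the trityl ether is cleaved. The fallback sets out from 23 and replaces hydrogenolysis by Lewis-acid dealkylation: BCl3 with pentamethylbenzene as cation scavenger in CH2Cl2 at −78 °C, then aqueous work-up, should remove the benzyl and trityl groups while the aryl methyl ether survives. It comes back to the route at 24 and makes no new compound (F0).

Further compounds

F1 | step 8 | 4-amino-3-(benzyloxy)-5-{(1R,2S)-1-[4-(benzyloxy)-3-methoxyphenyl]-1-hydroxy-3-(trityloxy)propan-2-yl}benzonitrile | COc1cc([C@H](O)[C@@H](c2cc(C#N)cc(OCc3ccccc3)c2N)COC(c2ccccc2)(c2ccccc2)c2ccccc2)ccc1OCc1ccccc1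
F2 | step 8 | 3-(benzyloxy)-4-bromo-5-{(1R,2S)-1-[4-(benzyloxy)-3-methoxyphenyl]-1-hydroxy-3-(trityloxy)propan-2-yl}benzonitrile | COc1cc([C@H](O)[C@@H](c2cc(C#N)cc(OCc3ccccc3)c2Br)COC(c2ccccc2)(c2ccccc2)c2ccccc2)ccc1OCc1ccccc1
F3 | step 11 | 5,7-bis(benzyloxy)-2-{(2R,3S)-7-(benzyloxy)-2-[4-(benzyloxy)-3-methoxyphenyl]-3-[(trityloxy)methyl]-2,3-dihydro-1-benzofuran-5-yl}-4H-chromen-4-one | COc1cc([C@@H]2Oc3c(OCc4ccccc4)cc(-c4cc(=O)c5c(OCc6ccccc6)cc(OCc6ccccc6)cc5o4)cc3[C@H]2COC(c2ccccc2)(c2ccccc2)c2ccccc2)ccc1OCc1ccccc1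
F4 | step 11 | 2,3-epoxide of flavone F3 (2,3-epoxyflavanone) | COc1cc([C@@H]2Oc3c(OCc4ccccc4)cc(C45OC4C(=O)c4c(OCc6ccccc6)cc(OCc6ccccc6)cc4O5)cc3[C@H]2COC(c2ccccc2)(c2ccccc2)c2ccccc2)ccc1OCc1ccccc1
F0 | step 12 | none | none
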